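**Retrosynthetic overview**
- The target is (2S)-7,3',4'-trihydroxy-8,5'-diprenylflavanone. The plan rests on the prenyl group at C8 of ring A, which sits between the two oxygen-bearing carbons C7 and C8a.
- C2–C1' is cut first: ring B arrives as an arylboronic acid that adds to C2=C3 of a chromone under rhodium/chiral-diene control, which sets C2.
- Ring C is opened at O1–C2 to an ortho-hydroxyaryl ynone, and this is traced back through C4–C4a to a phenol with hydrogen at C4a, C5 and C6.
- Ring A is cut across C8–C8a and C6–C7 into cyclobutenone (reacting as vinylketene) and a prenyl-substituted siloxyalkyne. The benzannulation places the prenyl group between a free hydroxyl (future O1) and a silyl ether (future O7).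
- Order of ring formation: ring A (step 4), ring C (step 7), ring B attached preformed (step 15).

Key step: step 4

Remark: ethyl 4-methylpent-3-enoate (1) is treated as a purchasable compound.
Remark: cyclobutenone is reached through 3-bromocyclobutanone, because a 2-bromocyclobutanone would ring-contract with base instead of eliminating cleanly.
Remark: the sense of induction of the diene ligand in step 15 is assigned by analogy with cyclic enones, where the (R,R)-diene leads to the (R)-β-aryl ketone. It is to be confirmed on the first run; the antipodal ligand is equally accessible.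

**Route**

Step 1
Reactants: 1 ethyl 4-methylpent-3-enoate
Product: 4 triisopropyl(5-methylhex-4-en-1-ynyloxy)silane, via dibromomethyl ketone 2 (not isolated), via lithium ynolate 3 (not isolated)
Conditions: CH2Br2, LiTMP (lithium 2,2,6,6-tetramethylpiperidide), THF, −78 °C; LiHMDS (LiN(SiMe3)2); n-BuLi, −78 °C → rt; TIPSCl, −78 → 0 °C
Reagents that add atoms: dibromomethane BrCBr; chlorotriisopropylsilane CC(C)[Si](Cl)(C(C)C)C(C)C
Why: Kowalski ester homologation, in which LiCHBr2 adds to the ester, the enolate of the dibromo ketone undergoes bromine–lithium exchange and 1,2-shift to the ynolate, and the hindered silyl chloride traps the ynolate on oxygen; an α-CH2 of arylacetate-like acidity is tolerated by this sequence.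

Step 2
Reactants: 5 3-oxocyclobutane-1-carboxylic acid
Product: 6 3-bromocyclobutan-1-one
Conditions: HgO, Br2, MgSO4, CH2Cl2, reflux
Reagents that add atoms: bromine BrBr
Why: Cristol–Firth variant of the Hunsdiecker reaction, in which the acyl hypobromite formed from the mercury carboxylate loses CO2 in a radical chain and gives the secondary bromide.

Step 3
Reactants: 6 3-bromocyclobutan-1-one
Product: 7 cyclobut-2-en-1-one
Conditions: n-Bu3N, neat, rt, reduced pressure, product collected at −78 °C
Reagents that add atoms: none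
Why: E1cB dehydrobromination of a β-bromo ketone by a high-boiling amine, with the volatile and polymerization-prone enone distilled out as it forms and used at once.

Step 4
Reactants: 4 triisopropyl(5-methylhex-4-en-1-ynyloxy)silane, 7 cyclobut-2-en-1-one
Product: 12 2-(3-methylbut-2-enyl)-3-(triisopropylsilyloxy)phenol, via vinylketene 8 (not isolated), via 4-vinylcyclobutenone 9 (not isolated), via dienylketene 10 (not isolated), via cyclohexadienone 11 (not isolated)
Conditions: toluene, 80 °C, slow addition of 7 to 4 (1.3 equiv), then 110 °C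
Reagents that add atoms: none
Why: Heating opens cyclobutenone 7 by four-electron electrocyclic cleavage to vinylketene 8, whose ketene C=C adds across the electron-rich triple bond of 4 in a [2+2] cycloaddition, the carbonyl carbon bonding to the prenyl-bearing alkyne carbon (future C8a–C8) and the vinyl-bearing carbon to the siloxy carbon (future C6–C7), to give 9. Four-electron opening of 9 then gives dienylketene 10, and ring A closes by thermal disrotatory six-electron electrocyclization (C8a–C4a) to dienone 11, which tautomerizes irreversibly to phenol 12. This is the Danheiser benzannulation of cyclobutenones with siloxyalkynes, a known route to resorcinol monosilyl ethers. No stereocenter is formed. The step needs regioselectivity only, and the polarization of the ynol ether secures it: the oxygen lone pair makes the prenyl-bearing carbon the nucleophilic one, so the prenyl group can only end up between the hydroxyl and the silyloxy carbons and the two oxygens emerge differentiated. Slow addition of 7 to an excess of 4 keeps the ketene concentration low, which should limit oligomerization of 7 and acylation of the product phenol by 8.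

Step 5
Reactants: 12 2-(3-methylbut-2-enyl)-3-(triisopropylsilyloxy)phenol
Product: 14 2-hydroxy-3-(3-methylbut-2-enyl)-4-(triisopropylsilyloxy)benzaldehyde, via salicyl alcohol 13 (not isolated)
Conditions: MgCl2, Et3N, (CH2O)n, THF, reflux; dilute aq HCl work-up
Reagents that add atoms: formaldehyde (from paraformaldehyde) C=O
Why: Magnesium-mediated ortho-formylation (Casnati–Skattebøl), in which the magnesium phenoxide delivers formaldehyde to the only free ortho carbon (future C4a) and a second formaldehyde oxidizes the benzylic alkoxide by hydride transfer, under non-acidic conditions that spare the prenyl group and the silyl ether.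

Step 6
Reactants: 14 2-hydroxy-3-(3-methylbut-2-enyl)-4-(triisopropylsilyloxy)benzaldehyde
Product: 15 2-(1-hydroxyprop-2-yn-1-yl)-6-(3-methylbut-2-enyl)-5-(triisopropylsilyloxy)phenol (racemic)
Conditions: HC≡CMgBr (3 equiv), THF, 0 °C → rt; aq NH4Cl
Reagents that add atoms: ethynylmagnesium bromide C#C[Mg]Br
Why: Grignard 1,2-addition to the aldehyde after the first equivalent has deprotonated the phenol; the carbinol center is of no consequence because the next step oxidizes it.

Step 7
Reactants: 15 2-(1-hydroxyprop-2-yn-1-yl)-6-(3-methylbut-2-enyl)-5-(triisopropylsilyloxy)phenol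
Product: 18 8-(3-methylbut-2-enyl)-7-(triisopropylsilyloxy)-4H-chromen-4-one, via ynone 16 (not isolated), via enaminone 17 (not isolated)
Conditions: MnO2, CH2Cl2, rt; filter; Et2NH, EtOH, rt; 1 M aq HCl, CH2Cl2, rt
Reagents that add atoms: none
Why: MnO2 oxidizes the benzylic propargylic alcohol to the ynone, diethylamine adds in conjugate fashion to give the (E)-enaminone, and mild acid triggers addition–elimination by the ortho hydroxyl at the β-carbon, a 6-endo closure that forms O1–C2 of ring C and excludes the 5-exo pathway.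

Step 8
Reactants: 18 8-(3-methylbut-2-enyl)-7-(triisopropylsilyloxy)-4H-chromen-4-one
Product: 20 7-(methoxymethoxy)-8-(3-methylbut-2-enyl)-4H-chromen-4-one, via tetrabutylammonium chromenolate 19 (not isolated)
Conditions: TBAF (n-Bu4NF), THF, 0 °C; then MOMCl, 0 °C → rt
Reagents that add atoms: chloromethyl methyl ether COCCl
Why: Fluoride cleaves the aryl silyl ether and the ammonium phenoxide is O-alkylated in the same flask, which exchanges the silyl group for an acetal that is inert to the aqueous hydroxide of step 15 and comes off together with the ring B acetals.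

Step 9
Reactants: 21 5-bromo-2-hydroxybenzaldehyde
Product: 22 2-(allyloxy)-5-bromobenzaldehyde
Conditions: allyl bromide, K2CO3, DMF, rt
Reagents that add atoms: allyl bromide C=CCBr
Why: Williamson etherification of an acidic, hydrogen-bonded phenol with a reactive allylic halide.

Step 10
Reactants: 22 2-(allyloxy)-5-bromobenzaldehyde
Product: 24 3-allyl-5-bromo-2-hydroxybenzaldehyde, via Claisen dienone 23 (not isolated)
Conditions: N,N-diethylaniline, 200 °C
Reagents that add atoms: none
Why: Aromatic Claisen rearrangement, in which the [3,3] shift can only reach the unsubstituted ortho carbon because the other one carries the formyl group, and enolization restores the arene.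

Step 11
Reactants: 24 3-allyl-5-bromo-2-hydroxybenzaldehyde
Product: 26 3-allyl-5-bromobenzene-1,2-diol, via aryl formate 25 (not isolated)
Conditions: H2O2 (30% aq), NaOH, THF/H2O, 0 °C → rt; aq HCl
Reagents that add atoms: hydrogen peroxide OO
Why: Dakin oxidation, in which hydroperoxide adds to the ortho-hydroxy aldehyde, aryl migration gives the formate and this is hydrolyzed in the flask, while the isolated terminal alkene is inert to alkaline peroxide.

Step 12
Reactants: 26 3-allyl-5-bromobenzene-1,2-diol
Product: 27 1-allyl-5-bromo-2,3-bis(methoxymethoxy)benzene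
Conditions: MOMCl, i-Pr2NEt, CH2Cl2, 0 °C → rt
Reagents that add atoms: chloromethyl methyl ether COCCl
Why: Double O-alkylation of the catechol with an α-chloro ether gives acetals that withstand organolithium reagents and aqueous base and are cleaved by mild acid.

Step 13
Reactants: 27 1-allyl-5-bromo-2,3-bis(methoxymethoxy)benzene
Product: 28 5-bromo-1,2-bis(methoxymethoxy)-3-(3-methylbut-2-enyl)benzene
Conditions: second-generation Grubbs catalyst (H2IMes)(PCy3)Cl2Ru=CHPh (cat.), 2-methyl-2-butene/CH2Cl2, 40 °C
Reagents that add atoms: 2-methylbut-2-ene CC=C(C)C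
Why: Olefin cross-metathesis of a terminal alkene with excess 2-methyl-2-butene, which turns the allyl group into the trisubstituted prenyl alkene with loss of propene.

Step 14
Reactants: 28 5-bromo-1,2-bis(methoxymethoxy)-3-(3-methylbut-2-enyl)benzene
Product: 31 [3,4-bis(methoxymethoxy)-5-(3-methylbut-2-enyl)phenyl]boronic acid, via aryllithium 29 (not isolated), via lithium aryltriisopropoxyborate 30 (not isolated)
Conditions: n-BuLi, THF, −78 °C; B(Oi-Pr)3, −78 °C → rt; aq NH4Cl
Reagents that add atoms: triisopropyl borate CC(C)OB(OC(C)C)OC(C)C; water O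
Why: Bromine–lithium exchange at −78 °C outruns deprotonation of the benzylic allylic CH2, the aryllithium is trapped by the borate, and mild aqueous work-up hydrolyzes the boronate without touching the acetals.

Step 15
Reactants: 20 7-(methoxymethoxy)-8-(3-methylbut-2-enyl)-4H-chromen-4-one, 31 [3,4-bis(methoxymethoxy)-5-(3-methylbut-2-enyl)phenyl]boronic acid
Product: 32 (2S)-2-[3,4-bis(methoxymethoxy)-5-(3-methylbut-2-enyl)phenyl]-7-(methoxymethoxy)-8-(3-methylbut-2-enyl)chroman-4-one
Conditions: [RhCl(C2H4)2]2 (2.5 mol%), (S,S)-2,5-diphenylbicyclo[2.2.2]octa-2,5-diene [(S,S)-Ph-bod] (5.5 mol%), KOH (0.2 equiv, aq), 31 (2 equiv), toluene/H2O, 40 °C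
Reagents that add atoms: none
Why: Hayashi–Miyaura asymmetric 1,4-addition of an arylboronic acid to a chromone, in which transmetalation gives an aryl–rhodium(diene) species, C2=C3 inserts with aryl delivery to the Re face of C2 under control of the C2-symmetric chiral diene, and water protonates the rhodium enolate to release the (2S)-flavanone and the hydroxo-rhodium catalyst.

Step 16
Reactants: 32 (2S)-2-[3,4-bis(methoxymethoxy)-5-(3-methylbut-2-enyl)phenyl]-7-(methoxymethoxy)-8-(3-methylbut-2-enyl)chroman-4-one
Product: 33 (2S)-2-[3,4-dihydroxy-5-(3-methylbut-2-enyl)phenyl]-7-hydroxy-8-(3-methylbut-2-enyl)chroman-4-one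
Conditions: 3 M aq HCl, MeOH, 40 °C, argon
Reagents that add atoms: none
Why: Acid-catalyzed acetal exchange with methanol cleaves the three MOM ethers under conditions too mild to protonate the trisubstituted alkenes or to open the pyranone ring, so the C2 configuration should be retained.

**Compound list**
1 | ethyl 4-methylpent-3-enoate | CCOC(=O)CC=C(C)C | starting material
2 | 1,1-dibromo-5-methylhex-4-en-2-one (as lithium enolate, formed in situ) | CC(C)=CCC(=O)C(Br)Br | intermediate
3 | lithium 5-methylhex-4-en-1-yn-1-olate (formed in situ) | CC(C)=CCC#C[O-].[Li+] | intermediate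
4 | triisopropyl(5-methylhex-4-en-1-ynyloxy)silane | CC(C)=CCC#CO[Si](C(C)C)(C(C)C)C(C)C | intermediate
5 | 3-oxocyclobutane-1-carboxylic acid | O=C1CC(C(=O)O)C1 | starting material
6 | 3-bromocyclobutan-1-one | O=C1CC(Br)C1 | intermediate
7 | cyclobut-2-en-1-one | O=C1CC=C1 | intermediate
8 | buta-1,3-dien-1-one (vinylketene, formed in situ) | C=CC=C=O | intermediate
9 | 2-(3-methylbut-2-enyl)-3-(triisopropylsilyloxy)-4-vinylcyclobut-2-en-1-one (racemic, formed in situ) | O=C1C(CC=C(C)C)=C(O[Si](C(C)C)(C(C)C)C(C)C)C1C=C | intermediate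
10 | (3E)-2-(3-methylbut-2-enyl)-3-(triisopropylsilyloxy)hexa-1,3,5-trien-1-one (formed in situ) | O=C=C(CC=C(C)C)/C(O[Si](C(C)C)(C(C)C)C(C)C)=C\C=C | intermediate
11 | 2-(3-methylbut-2-enyl)-3-(triisopropylsilyloxy)cyclohexa-2,4-dien-1-one (formed in situ) | O=C1CC=CC(O[Si](C(C)C)(C(C)C)C(C)C)=C1CC=C(C)C | intermediate
12 | 2-(3-methylbut-2-enyl)-3-(triisopropylsilyloxy)phenol | CC(C)=CCc1c(O)cccc1O[Si](C(C)C)(C(C)C)C(C)C | intermediate
13 | 2-(hydroxymethyl)-6-(3-methylbut-2-enyl)-5-(triisopropylsilyloxy)phenol (as magnesium salt, formed in situ) | OCc1ccc(O[Si](C(C)C)(C(C)C)C(C)C)c(CC=C(C)C)c1O | intermediate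
14 | 2-hydroxy-3-(3-methylbut-2-enyl)-4-(triisopropylsilyloxy)benzaldehyde | O=Cc1ccc(O[Si](C(C)C)(C(C)C)C(C)C)c(CC=C(C)C)c1O | intermediate
15 | 2-(1-hydroxyprop-2-yn-1-yl)-6-(3-methylbut-2-enyl)-5-(triisopropylsilyloxy)phenol (racemic) | C#CC(O)c1ccc(O[Si](C(C)C)(C(C)C)C(C)C)c(CC=C(C)C)c1O | intermediate
16 | 1-[2-hydroxy-3-(3-methylbut-2-enyl)-4-(triisopropylsilyloxy)phenyl]prop-2-yn-1-one (formed in situ) | C#CC(=O)c1ccc(O[Si](C(C)C)(C(C)C)C(C)C)c(CC=C(C)C)c1O | intermediate
17 | (E)-3-(diethylamino)-1-[2-hydroxy-3-(3-methylbut-2-enyl)-4-(triisopropylsilyloxy)phenyl]prop-2-en-1-one (formed in situ) | CCN(CC)/C=C/C(=O)c1ccc(O[Si](C(C)C)(C(C)C)C(C)C)c(CC=C(C)C)c1O | intermediate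
18 | 8-(3-methylbut-2-enyl)-7-(triisopropylsilyloxy)-4H-chromen-4-one | O=c1ccoc2c(CC=C(C)C)c(O[Si](C(C)C)(C(C)C)C(C)C)ccc12 | intermediate
19 | tetrabutylammonium 8-(3-methylbut-2-enyl)-4-oxo-4H-chromen-7-olate (formed in situ) | CCCC[N+](CCCC)(CCCC)CCCC.[O-]c1ccc2c(=O)ccoc2c1CC=C(C)C | intermediate
20 | 7-(methoxymethoxy)-8-(3-methylbut-2-enyl)-4H-chromen-4-one | COCOc1ccc2c(=O)ccoc2c1CC=C(C)C | intermediate
21 | 5-bromo-2-hydroxybenzaldehyde | O=Cc1cc(Br)ccc1O | starting material
22 | 2-(allyloxy)-5-bromobenzaldehyde | O=Cc1cc(Br)ccc1OCC=C | intermediate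
23 | 5-allyl-3-bromo-6-oxocyclohexa-1,3-diene-1-carbaldehyde (racemic, formed in situ) | O=CC1=CC(Br)=CC(CC=C)C1=O | intermediate
24 | 3-allyl-5-bromo-2-hydroxybenzaldehyde | O=Cc1cc(Br)cc(CC=C)c1O | intermediate
25 | 3-allyl-5-bromo-2-hydroxyphenyl formate (formed in situ) | O=COc1cc(Br)cc(CC=C)c1O | intermediate
26 | 3-allyl-5-bromobenzene-1,2-diol | Oc1cc(Br)cc(CC=C)c1O | intermediate
27 | 1-allyl-5-bromo-2,3-bis(methoxymethoxy)benzene | C=CCc1cc(Br)cc(OCOC)c1OCOC | intermediate
28 | 5-bromo-1,2-bis(methoxymethoxy)-3-(3-methylbut-2-enyl)benzene | CC(C)=CCc1cc(Br)cc(OCOC)c1OCOC | intermediate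
29 | [3,4-bis(methoxymethoxy)-5-(3-methylbut-2-enyl)phenyl]lithium (formed in situ) | [Li]c1cc(CC=C(C)C)c(OCOC)c(OCOC)c1 | intermediate
30 | lithium [3,4-bis(methoxymethoxy)-5-(3-methylbut-2-enyl)phenyl]triisopropoxyborate (formed in situ) | [Li+].CC(C)O[B-](OC(C)C)(OC(C)C)c1cc(CC=C(C)C)c(OCOC)c(OCOC)c1 | intermediate
31 | [3,4-bis(methoxymethoxy)-5-(3-methylbut-2-enyl)phenyl]boronic acid | CC(C)=CCc1cc(B(O)O)cc(OCOC)c1OCOC | intermediate
32 | (2S)-2-[3,4-bis(methoxymethoxy)-5-(3-methylbut-2-enyl)phenyl]-7-(methoxymethoxy)-8-(3-methylbut-2-enyl)chroman-4-one | CC(C)=CCc1cc([C@@H]2CC(=O)c3ccc(OCOC)c(CC=C(C)C)c3O2)cc(OCOC)c1OCOC | intermediate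
33 | (2S)-2-[3,4-dihydroxy-5-(3-methylbut-2-enyl)phenyl]-7-hydroxy-8-(3-methylbut-2-enyl)chroman-4-one | CC(C)=CCc1cc([C@@H]2CC(=O)c3ccc(O)c(CC=C(C)C)c3O2)cc(O)c1O | target

**Step count**
Total: 16 steps.
Longest linear sequence: 9 steps (steps 2, 3, 4, 5, 6, 7, 8, 15, 16).

**Steps most likely to fail**

Step 4. Cyclobutenone may oligomerize before or after ring opening, the product phenol may be acylated by the ketene, or the skipped enyne of 4 may isomerize at 80–110 °C, so that little of the ketene is captured by the alkyne. The fallback builds the same arene by directed ortho-metalation. It replaces compounds 4 and 7; no earlier numbered compound contains ring A, so it sets out from purchased 1,3-bis(methoxymethoxy)benzene F1 and comes back to the route at compound 12. Lithiation of F1 with n-BuLi (THF, 0 °C) between the two acetal oxygens should give [2,6-bis(methoxymethoxy)phenyl]lithium F2. With CuBr·SMe2 (cat.) and 1-bromo-3-methylbut-2-ene this should give 1,3-bis(methoxymethoxy)-2-(3-methylbut-2-enyl)benzene F3. Brief treatment with HCl in MeOH at rt should free 2-(3-methylbut-2-enyl)benzene-1,3-diol F4. Because F4 is symmetric, silylation of either hydroxyl with TIPSCl (1 equiv) and imidazole in DMF gives 12; bis-silyl ether and unreacted diol would be separated and recycled.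

Step 15. Insertion of the electron-rich 7-alkoxychromone may be slow enough for protodeboronation of 31 and catalyst decay to win, or the diene–rhodium aryl species may discriminate poorly between the two faces of C2. The fallback sets the stereocenter by resolution instead of by enantioselective C–C bond formation. It sets out from compounds 20 and 31 and comes back at compound 32. Addition of 31 to 20 with the achiral, highly active [Rh(OH)(cod)]2 (cod = cycloocta-1,5-diene; dioxane/H2O, 50 °C) should give racemic 2-[3,4-bis(methoxymethoxy)-5-(3-methylbut-2-enyl)phenyl]-7-(methoxymethoxy)-8-(3-methylbut-2-enyl)chroman-4-one F5. Kinetic resolution by asymmetric transfer hydrogenation follows, with Cp*RhCl[(R,R)-TsDPEN] or its antipode in HCO2H/Et3N and EtOAc at rt, stopped near half conversion. The catalyst antipode is chosen on a small scale so that the (2R)-ketone is the fast-reacting one. It is reduced to (2R,4R)-2-[3,4-bis(methoxymethoxy)-5-(3-methylbut-2-enyl)phenyl]-7-(methoxymethoxy)-8-(3-methylbut-2-enyl)chroman-4-ol F6, which is removed by chromatography, while (2S)-ketone 32 is recovered.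

Step 16. The freed ortho phenols may add to the prenyl double bonds under acid (chroman formation), or the pyranone may open and reclose with loss of configuration at C2 before all three acetals are gone. The fallback uses silyl protection throughout and fluoride at the end. It sets out from compounds 18 and 26 and comes back at compound 33.
- Catechol 26 is silylated (TBSCl, imidazole, DMF) to 3-allyl-5-bromo-1,2-bis(tert-butyldimethylsilyloxy)benzene F7.
- Cross-metathesis as in step 13 should give 5-bromo-1,2-bis(tert-butyldimethylsilyloxy)-3-(3-methylbut-2-enyl)benzene F8.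
- n-BuLi at −78 °C gives [3,4-bis(tert-butyldimethylsilyloxy)-5-(3-methylbut-2-enyl)phenyl]lithium F9, B(Oi-Pr)3 gives lithium [3,4-bis(tert-butyldimethylsilyloxy)-5-(3-methylbut-2-enyl)phenyl]triisopropoxyborate F10, and aq NH4Cl gives [3,4-bis(tert-butyldimethylsilyloxy)-5-(3-methylbut-2-enyl)phenyl]boronic acid F11.
- Conjugate addition of F11 to the silyl-protected chromone 18 uses [RhCl(C2H4)2]2 and (S,S)-Ph-bod with Et3N in place of KOH, so that the aryl silyl ethers do not meet hydroxide. It should give (2S)-2-[3,4-bis(tert-butyldimethylsilyloxy)-5-(3-methylbut-2-enyl)phenyl]-8-(3-methylbut-2-enyl)-7-(triisopropylsilyloxy)chroman-4-one F12.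
- HF·pyridine in THF/pyridine at 0 °C should remove all three silyl groups under nearly neutral conditions and give 33.

**Further compounds**
F1 | step 4 | 1,3-bis(methoxymethoxy)benzene (purchased) | COCOc1cccc(OCOC)c1
F2 | step 4 | [2,6-bis(methoxymethoxy)phenyl]lithium (formed in situ) | [Li]c1c(OCOC)cccc1OCOC
F3 | step 4 | 1,3-bis(methoxymethoxy)-2-(3-methylbut-2-enyl)benzene | CC(C)=CCc1c(OCOC)cccc1OCOC
F4 | step 4 | 2-(3-methylbut-2-enyl)benzene-1,3-diol | CC(C)=CCc1c(O)cccc1O
F5 | step 15 | racemic 2-[3,4-bis(methoxymethoxy)-5-(3-methylbut-2-enyl)phenyl]-7-(methoxymethoxy)-8-(3-methylbut-2-enyl)chroman-4-one | CC(C)=CCc1cc(C2CC(=O)c3ccc(OCOC)c(CC=C(C)C)c3O2)cc(OCOC)c1OCOC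
F6 | step 15 | (2R,4R)-2-[3,4-bis(methoxymethoxy)-5-(3-methylbut-2-enyl)phenyl]-7-(methoxymethoxy)-8-(3-methylbut-2-enyl)chroman-4-ol | CC(C)=CCc1cc([C@H]2C[C@@H](O)c3ccc(OCOC)c(CC=C(C)C)c3O2)cc(OCOC)c1OCOC
F7 | step 16 | 3-allyl-5-bromo-1,2-bis(tert-butyldimethylsilyloxy)benzene | C=CCc1cc(Br)cc(O[Si](C)(C)C(C)(C)C)c1O[Si](C)(C)C(C)(C)C
F8 | step 16 | 5-bromo-1,2-bis(tert-butyldimethylsilyloxy)-3-(3-methylbut-2-enyl)benzene | CC(C)=CCc1cc(Br)cc(O[Si](C)(C)C(C)(C)C)c1O[Si](C)(C)C(C)(C)C
F9 | step 16 | [3,4-bis(tert-butyldimethylsilyloxy)-5-(3-methylbut-2-enyl)phenyl]lithium (formed in situ) | [Li]c1cc(CC=C(C)C)c(O[Si](C)(C)C(C)(C)C)c(O[Si](C)(C)C(C)(C)C)c1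
F10 | step 16 | lithium [3,4-bis(tert-butyldimethylsilyloxy)-5-(3-methylbut-2-enyl)phenyl]triisopropoxyborate (formed in situ) | [Li+].CC(C)O[B-](OC(C)C)(OC(C)C)c1cc(CC=C(C)C)c(O[Si](C)(C)C(C)(C)C)c(O[Si](C)(C)C(C)(C)C)c1
F11 | step 16 | [3,4-bis(tert-butyldimethylsilyloxy)-5-(3-methylbut-2-enyl)phenyl]boronic acid | CC(C)=CCc1cc(B(O)O)cc(O[Si](C)(C)C(C)(C)C)c1O[Si](C)(C)C(C)(C)C
F12 | step 16 | (2S)-2-[3,4-bis(tert-butyldimethylsilyloxy)-5-(3-methylbut-2-enyl)phenyl]-8-(3-methylbut-2-enyl)-7-(triisopropylsilyloxy)chroman-4-one | CC(C)=CCc1cc([C@@H]2CC(=O)c3ccc(O[Si](C(C)C)(C(C)C)C(C)C)c(CC=C(C)C)c3O2)cc(O[Si](C)(C)C(C)(C)C)c1O[Si](C)(C)C(C)(C)C
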